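**Retrosynthetic overview**
- The target comes from its tri-O-benzyl ether by hydrogenolysis. The pyranone ring is formed last, by Algar–Flynn–Oyamada cyclisation of a 2'-hydroxychalcone.
- The chalcone comes from a Claisen–Schmidt aldol of an o-hydroxyacetophenone with benzaldehyde. The acetyl group is put ortho to the only free phenol OH (Mg-mediated formylation, MeMgBr, MnO2).
- The phenethyl carbinol (latent ketone) comes from Grignard opening of a chroman-2-ol.
- Key disconnection: the aryl–CH bond, made by an asymmetric iminium-catalysed Michael (Friedel–Crafts-type) addition of 3,5-bis(benzyloxy)phenol to an (E)-5-arylpent-2-enal. This sets the (R) centre and closes a temporary lactol ring.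
- The enal comes from eugenol (benzylation, hydroboration–oxidation, oxidation, Wittig). All aromatic rings are bought.

Assumption: the target is made as the open keto-phenol form with the (R) centre (CIP: flavone C-8 > CH2C=O > CH2CH2Ar > H); 3,5-bis(benzyloxy)phenol, 2-phenylethylmagnesium chloride solution and the (S)-diphenylprolinol TMS ether catalyst are bought.

**Step 1**
Reactants: 1 eugenol
Product: 2 4-allyl-1-(benzyloxy)-2-methoxybenzene
Conditions: BnBr (1.1 equiv), K2CO3, DMF, rt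
Reagents that add atoms: benzyl bromide BrCc1ccccc1
Why: Williamson ether synthesis; the benzyl group masks the guaiacol OH until the final hydrogenolysis.

**Step 2**
Reactants: 2 4-allyl-1-(benzyloxy)-2-methoxybenzene
Product: 4 3-[4-(benzyloxy)-3-methoxyphenyl]propan-1-ol, via B-alkyl-9-BBN adduct 3 (not isolated)
Conditions: 9-BBN (0.5 M in THF), 0 °C→rt; then 3 M NaOH, 30% H2O2, 0 °C→rt
Reagents that add atoms: hydrogen peroxide OO
Why: Hydroboration–oxidation; 9-BBN adds anti-Markovnikov to the terminal alkene and alkaline peroxide converts the C–B bond into the primary alcohol.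

**Step 3**
Reactants: 4 3-[4-(benzyloxy)-3-methoxyphenyl]propan-1-ol
Product: 5 3-[4-(benzyloxy)-3-methoxyphenyl]propanal
Conditions: DMP (1.2 equiv), CH2Cl2, 0 °C→rt
Reagents that add atoms: none
Why: Dess–Martin oxidation stops at the aldehyde and leaves the benzyl ether and the arene untouched.

**Step 4**
Reactants: 5 3-[4-(benzyloxy)-3-methoxyphenyl]propanal
Product: 6 (2E)-5-[4-(benzyloxy)-3-methoxyphenyl]pent-2-enal
Conditions: Ph3P=CHCHO (1.2 equiv), toluene, 80 °C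
Reagents that add atoms: (triphenylphosphoranylidene)acetaldehyde O=CC=P(c1ccccc1)(c1ccccc1)c1ccccc1
Why: Wittig olefination with the stabilised formylmethylene ylide gives the (E)-enal selectively.

**Step 5**
Reactants: 6 (2E)-5-[4-(benzyloxy)-3-methoxyphenyl]pent-2-enal; 7 3,5-bis(benzyloxy)phenol
Product: 9 (4R)-5,7-bis(benzyloxy)-4-{2-[4-(benzyloxy)-3-methoxyphenyl]ethyl}-3,4-dihydro-2H-chromen-2-ol (anomer mixture), via open-chain hydroxy aldehyde 8 (not isolated)
Conditions: 7 (1.2 equiv), (S)-α,α-diphenylprolinol TMS ether (20 mol%), PhCO2H (20 mol%), toluene, 0 °C, 48 h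
Reagents that add atoms: none
Why: Iminium-catalysed asymmetric Michael (Friedel–Crafts-type conjugate) addition: the CPh2OTMS group of the (S)-catalyst shields the Si face of C-3 of the (E,E)-iminium ion, so the phenol ortho-carbon adds to the Re face and gives the (R) centre, and the ortho-OH then closes the lactol, which places the chain next to the only free oxygen.

**Step 6**
Reactants: 9 (4R)-lactol; 10 2-phenylethylmagnesium chloride
Product: 11 3,5-bis(benzyloxy)-2-{(3R,5RS)-1-[4-(benzyloxy)-3-methoxyphenyl]-5-hydroxy-7-phenylheptan-3-yl}phenol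
Conditions: 10 (3.5 equiv, 1 M in THF), THF, −20 °C→rt; sat. aq NH4Cl
Reagents that add atoms: none
Why: Grignard addition to the ring-opened hydroxy aldehyde form of the lactol (the first equivalent deprotonates it) gives the secondary alcohol as a latent ketone; the carbinol epimers are irrelevant and the (R) centre is not enolisable.

**Step 7**
Reactants: 11 phenol diol
Product: 13 4,6-bis(benzyloxy)-2-hydroxy-3-{(3R,5RS)-1-[4-(benzyloxy)-3-methoxyphenyl]-5-hydroxy-7-phenylheptan-3-yl}benzaldehyde, via ortho-hydroxymethyl phenol 12 (not isolated)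
Conditions: MgCl2 (3 equiv), Et3N (5 equiv), (CH2O)n (8 equiv), MeCN, reflux; 1 M HCl work-up
Reagents that add atoms: paraformaldehyde (as formaldehyde) C=O
Why: Casnati–Skattebøl magnesium-mediated ortho-formylation: the ArO–MgCl chelate delivers formaldehyde only to the single free ortho position, and a second formaldehyde oxidises the hydroxymethyl intermediate by hydride transfer.

**Step 8**
Reactants: 13 salicylaldehyde
Product: 14 3,5-bis(benzyloxy)-2-{(3R,5RS)-1-[4-(benzyloxy)-3-methoxyphenyl]-5-hydroxy-7-phenylheptan-3-yl}-6-[(1RS)-1-hydroxyethyl]phenol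
Conditions: MeMgBr (4.5 equiv), THF, −20→0 °C; pH 7 buffer quench; crude used at once
Reagents that add atoms: methylmagnesium bromide C[Mg]Br
Why: Chelation-assisted Grignard addition to the aldehyde after both OH groups are deprotonated.

**Step 9**
Reactants: 14 benzylic carbinol
Product: 15 1-[4,6-bis(benzyloxy)-2-hydroxy-3-{(3R,5RS)-1-[4-(benzyloxy)-3-methoxyphenyl]-5-hydroxy-7-phenylheptan-3-yl}phenyl]ethan-1-one
Conditions: activated MnO2 (15 equiv), CH2Cl2, rt
Reagents that add atoms: none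
Why: MnO2 oxidises only the activated benzylic alcohol to the hydrogen-bonded o-hydroxyacetophenone; the aliphatic carbinol is inert.

**Step 10**
Reactants: 15 o-hydroxyacetophenone; 16 benzaldehyde
Product: 18 (2E)-1-[4,6-bis(benzyloxy)-2-hydroxy-3-{(3R,5RS)-1-[4-(benzyloxy)-3-methoxyphenyl]-5-hydroxy-7-phenylheptan-3-yl}phenyl]-3-phenylprop-2-en-1-one, via aldol adduct 17 (not isolated)
Conditions: 16 (1.5 equiv), 50% aq KOH, EtOH/THF, rt, 48 h; then dilute HCl
Reagents that add atoms: none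
Why: Claisen–Schmidt aldol condensation: the acetyl enolate adds to non-enolisable benzaldehyde and E1cB dehydration gives the (E)-chalcone; the side chain is still an alcohol, so no second enolisable carbonyl competes.

**Step 11**
Reactants: 18 chalcone alcohol
Product: 19 (2E)-1-[4,6-bis(benzyloxy)-2-hydroxy-3-{(3R)-1-[4-(benzyloxy)-3-methoxyphenyl]-5-oxo-7-phenylheptan-3-yl}phenyl]-3-phenylprop-2-en-1-one
Conditions: DMP (1.3 equiv), CH2Cl2, 0 °C→rt
Reagents that add atoms: none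
Why: Dess–Martin oxidation of the remaining secondary alcohol to the ketone; the chelated 2'-OH and the enone are inert, and the stereocentre is β to the new ketone so it cannot epimerise.

**Step 12**
Reactants: 19 keto chalcone
Product: 21 5,7-bis(benzyloxy)-8-{(3R)-1-[4-(benzyloxy)-3-methoxyphenyl]-5-oxo-7-phenylheptan-3-yl}-3-hydroxy-2-phenyl-4H-chromen-4-one, via trans-dihydroflavonol 20 (not isolated)
Conditions: 30% H2O2 (6 equiv), 2 M NaOH, MeOH/THF, 0 °C→rt; then AcOH; recrystallise (EtOAc/hexane) to upgrade ee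
Reagents that add atoms: hydrogen peroxide OO
Why: Algar–Flynn–Oyamada reaction: alkaline peroxide epoxidises the enone, the 2'-phenoxide closes the pyranone ring 6-endo and the dihydroflavonol is oxidised to the flavonol; only the OH next to the chain is free, so only the 8-substituted flavonol can form.

**Step 13**
Reactants: 21 tri-O-benzyl flavonol
Product: 22 3,5,7-trihydroxy-8-[(3R)-1-(4-hydroxy-3-methoxyphenyl)-5-oxo-7-phenylheptan-3-yl]-2-phenyl-4H-chromen-4-one
Conditions: H2 (1 atm), 10% Pd/C, THF/MeOH, rt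
Reagents that add atoms: none
Why: Catalytic hydrogenolysis removes the three benzyl ethers; the chromone C2=C3, the ketone and the C–C-bonded stereocentre are untouched at 1 atm.

**Compound list**
1 | eugenol (4-allyl-2-methoxyphenol) | COc1cc(CC=C)ccc1O | starting material
2 | 4-allyl-1-(benzyloxy)-2-methoxybenzene | COc1cc(CC=C)ccc1OCc1ccccc1 | intermediate
3 | 9-{3-[4-(benzyloxy)-3-methoxyphenyl]propyl}-9-borabicyclo[3.3.1]nonane | COc1cc(CCCB2C3CCCC2CCC3)ccc1OCc1ccccc1 | intermediate (not isolated)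
4 | 3-[4-(benzyloxy)-3-methoxyphenyl]propan-1-ol | COc1cc(CCCO)ccc1OCc1ccccc1 | intermediate
5 | 3-[4-(benzyloxy)-3-methoxyphenyl]propanal | COc1cc(CCC=O)ccc1OCc1ccccc1 | intermediate
6 | (2E)-5-[4-(benzyloxy)-3-methoxyphenyl]pent-2-enal | COc1cc(CC/C=C/C=O)ccc1OCc1ccccc1 | intermediate
7 | 3,5-bis(benzyloxy)phenol | Oc1cc(OCc2ccccc2)cc(OCc2ccccc2)c1 | starting material
8 | (3R)-3-[2,4-bis(benzyloxy)-6-hydroxyphenyl]-5-[4-(benzyloxy)-3-methoxyphenyl]pentanal | COc1cc(CC[C@H](CC=O)c2c(O)cc(OCc3ccccc3)cc2OCc2ccccc2)ccc1OCc1ccccc1 | intermediate (not isolated)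
9 | (4R)-5,7-bis(benzyloxy)-4-{2-[4-(benzyloxy)-3-methoxyphenyl]ethyl}-3,4-dihydro-2H-chromen-2-ol (anomer mixture) | COc1cc(CC[C@@H]2CC(O)Oc3cc(OCc4ccccc4)cc(OCc4ccccc4)c32)ccc1OCc1ccccc1 | intermediate
10 | 2-phenylethylmagnesium chloride | Cl[Mg]CCc1ccccc1 | starting material
11 | 3,5-bis(benzyloxy)-2-{(3R,5RS)-1-[4-(benzyloxy)-3-methoxyphenyl]-5-hydroxy-7-phenylheptan-3-yl}phenol | COc1cc(CC[C@H](CC(O)CCc2ccccc2)c2c(O)cc(OCc3ccccc3)cc2OCc2ccccc2)ccc1OCc1ccccc1 | intermediate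
12 | 3,5-bis(benzyloxy)-2-{(3R,5RS)-1-[4-(benzyloxy)-3-methoxyphenyl]-5-hydroxy-7-phenylheptan-3-yl}-6-(hydroxymethyl)phenol | COc1cc(CC[C@H](CC(O)CCc2ccccc2)c2c(O)c(CO)c(OCc3ccccc3)cc2OCc2ccccc2)ccc1OCc1ccccc1 | intermediate (not isolated)
13 | 4,6-bis(benzyloxy)-2-hydroxy-3-{(3R,5RS)-1-[4-(benzyloxy)-3-methoxyphenyl]-5-hydroxy-7-phenylheptan-3-yl}benzaldehyde | COc1cc(CC[C@H](CC(O)CCc2ccccc2)c2c(O)c(C=O)c(OCc3ccccc3)cc2OCc2ccccc2)ccc1OCc1ccccc1 | intermediate
14 | 3,5-bis(benzyloxy)-2-{(3R,5RS)-1-[4-(benzyloxy)-3-methoxyphenyl]-5-hydroxy-7-phenylheptan-3-yl}-6-[(1RS)-1-hydroxyethyl]phenol | COc1cc(CC[C@H](CC(O)CCc2ccccc2)c2c(O)c(C(C)O)c(OCc3ccccc3)cc2OCc2ccccc2)ccc1OCc1ccccc1 | intermediate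
15 | 1-[4,6-bis(benzyloxy)-2-hydroxy-3-{(3R,5RS)-1-[4-(benzyloxy)-3-methoxyphenyl]-5-hydroxy-7-phenylheptan-3-yl}phenyl]ethan-1-one | COc1cc(CC[C@H](CC(O)CCc2ccccc2)c2c(O)c(C(C)=O)c(OCc3ccccc3)cc2OCc2ccccc2)ccc1OCc1ccccc1 | intermediate
16 | benzaldehyde | O=Cc1ccccc1 | starting material
17 | 1-[4,6-bis(benzyloxy)-2-hydroxy-3-{(3R,5RS)-1-[4-(benzyloxy)-3-methoxyphenyl]-5-hydroxy-7-phenylheptan-3-yl}phenyl]-3-hydroxy-3-phenylpropan-1-one (carbinol epimers) | COc1cc(CC[C@H](CC(O)CCc2ccccc2)c2c(O)c(C(=O)CC(O)c3ccccc3)c(OCc3ccccc3)cc2OCc2ccccc2)ccc1OCc1ccccc1 | intermediate (not isolated)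
18 | (2E)-1-[4,6-bis(benzyloxy)-2-hydroxy-3-{(3R,5RS)-1-[4-(benzyloxy)-3-methoxyphenyl]-5-hydroxy-7-phenylheptan-3-yl}phenyl]-3-phenylprop-2-en-1-one | COc1cc(CC[C@H](CC(O)CCc2ccccc2)c2c(O)c(C(=O)/C=C/c3ccccc3)c(OCc3ccccc3)cc2OCc2ccccc2)ccc1OCc1ccccc1 | intermediate
19 | (2E)-1-[4,6-bis(benzyloxy)-2-hydroxy-3-{(3R)-1-[4-(benzyloxy)-3-methoxyphenyl]-5-oxo-7-phenylheptan-3-yl}phenyl]-3-phenylprop-2-en-1-one | COc1cc(CC[C@H](CC(=O)CCc2ccccc2)c2c(O)c(C(=O)/C=C/c3ccccc3)c(OCc3ccccc3)cc2OCc2ccccc2)ccc1OCc1ccccc1 | intermediate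
20 | 5,7-bis(benzyloxy)-8-{(3R)-1-[4-(benzyloxy)-3-methoxyphenyl]-5-oxo-7-phenylheptan-3-yl}-3-hydroxy-2-phenyl-2,3-dihydro-4H-chromen-4-one (2,3-trans, both trans diastereomers) | COc1cc(CC[C@H](CC(=O)CCc2ccccc2)c2c(OCc3ccccc3)cc(OCc3ccccc3)c3c2OC(c2ccccc2)C(O)C3=O)ccc1OCc1ccccc1 | intermediate (not isolated)
21 | 5,7-bis(benzyloxy)-8-{(3R)-1-[4-(benzyloxy)-3-methoxyphenyl]-5-oxo-7-phenylheptan-3-yl}-3-hydroxy-2-phenyl-4H-chromen-4-one | COc1cc(CC[C@H](CC(=O)CCc2ccccc2)c2c(OCc3ccccc3)cc(OCc3ccccc3)c3c(=O)c(O)c(-c4ccccc4)oc23)ccc1OCc1ccccc1 | intermediate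
22 | 3,5,7-trihydroxy-8-[(3R)-1-(4-hydroxy-3-methoxyphenyl)-5-oxo-7-phenylheptan-3-yl]-2-phenyl-4H-chromen-4-one (CNP0164153.1) | COc1cc(CC[C@H](CC(=O)CCc2ccccc2)c2c(O)cc(O)c3c(=O)c(O)c(-c4ccccc4)oc23)ccc1O | target

**Totals**
Total step count: 13. Longest linear sequence: 13 steps (1 → 22); 7, 10 and 16 are bought and enter at steps 5, 6 and 10.

**Three steps most likely to fail**

Step 5 (key Michael addition). Risks are ee below about 90 %, some para- or bis-alkylation of the phenol, and slow turnover with the γ-enolisable enal. The fallback sets out from aldehyde 5 and phenol 7 and comes back at lactol 9. Knoevenagel condensation of 5 with Meldrum's acid (pyrrolidinium acetate, benzene, rt) gives the alkylidene Meldrum's acid F1. Yb(OTf)3-catalysed Friedel–Crafts-type conjugate addition of 7 (MeNO2, 80 °C), followed by lactonisation with loss of acetone and CO2, gives the racemic dihydrocoumarin F2. Preparative chiral SFC gives the (4R)-dihydrocoumarin F3, and DIBAL-H (toluene, −78 °C) reduces it to 9.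

Step 8 (MeMgBr addition). The free o-hydroxybenzylic carbinol 14 on a trioxygenated ring ionises easily to an o-quinone methide and may not survive isolation. The fallback sets out from 13 and comes back at 15. MOMCl/K2CO3 in acetone protects only the phenol and gives the MOM-protected aldehyde F4. MeMgBr gives the MOM-protected carbinol F5, which has no quinone-methide pathway. MnO2 gives the MOM-protected acetophenone F6, and HCl in MeOH at rt removes the MOM group to give 15.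

Step 12 (Algar–Flynn–Oyamada). Chalcones with a 6'-alkoxy group can close 5-exo to aurones instead of flavonols. The fallback sets out from 19 and comes back at 21. Catalytic I2 in DMSO at 120 °C cyclises and dehydrogenates 19 to the flavone F7. Dimethyldioxirane (acetone/CH2Cl2, 0 °C) gives the flavone 2,3-epoxide F8, and catalytic TsOH opens it to the 3-hydroxyflavone 21.

**Further compounds**
F1 | step 5 | 5-{3-[4-(benzyloxy)-3-methoxyphenyl]propylidene}-2,2-dimethyl-1,3-dioxane-4,6-dione | COc1cc(CCC=C2C(=O)OC(C)(C)OC2=O)ccc1OCc1ccccc1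
F2 | step 5 | rac-5,7-bis(benzyloxy)-4-{2-[4-(benzyloxy)-3-methoxyphenyl]ethyl}-3,4-dihydro-2H-chromen-2-one | COc1cc(CCC2CC(=O)Oc3cc(OCc4ccccc4)cc(OCc4ccccc4)c32)ccc1OCc1ccccc1
F3 | step 5 | (4R)-5,7-bis(benzyloxy)-4-{2-[4-(benzyloxy)-3-methoxyphenyl]ethyl}-3,4-dihydro-2H-chromen-2-one | COc1cc(CC[C@@H]2CC(=O)Oc3cc(OCc4ccccc4)cc(OCc4ccccc4)c32)ccc1OCc1ccccc1
F4 | step 8 | 4,6-bis(benzyloxy)-3-{(3R,5RS)-1-[4-(benzyloxy)-3-methoxyphenyl]-5-hydroxy-7-phenylheptan-3-yl}-2-(methoxymethoxy)benzaldehyde | COc1cc(CC[C@H](CC(O)CCc2ccccc2)c2c(OCOC)c(C=O)c(OCc3ccccc3)cc2OCc2ccccc2)ccc1OCc1ccccc1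
F5 | step 8 | 1-[4,6-bis(benzyloxy)-3-{(3R,5RS)-1-[4-(benzyloxy)-3-methoxyphenyl]-5-hydroxy-7-phenylheptan-3-yl}-2-(methoxymethoxy)phenyl]ethan-1-ol | COc1cc(CC[C@H](CC(O)CCc2ccccc2)c2c(OCOC)c(C(C)O)c(OCc3ccccc3)cc2OCc2ccccc2)ccc1OCc1ccccc1
F6 | step 8 | 1-[4,6-bis(benzyloxy)-3-{(3R,5RS)-1-[4-(benzyloxy)-3-methoxyphenyl]-5-hydroxy-7-phenylheptan-3-yl}-2-(methoxymethoxy)phenyl]ethan-1-one | COc1cc(CC[C@H](CC(O)CCc2ccccc2)c2c(OCOC)c(C(C)=O)c(OCc3ccccc3)cc2OCc2ccccc2)ccc1OCc1ccccc1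
F7 | step 12 | 5,7-bis(benzyloxy)-8-{(3R)-1-[4-(benzyloxy)-3-methoxyphenyl]-5-oxo-7-phenylheptan-3-yl}-2-phenyl-4H-chromen-4-one | COc1cc(CC[C@H](CC(=O)CCc2ccccc2)c2c(OCc3ccccc3)cc(OCc3ccccc3)c3c(=O)cc(-c4ccccc4)oc23)ccc1OCc1ccccc1
F8 | step 12 | 2,3-epoxide of F7 (2,3-epoxy-2,3-dihydroflavone) | COc1cc(CC[C@H](CC(=O)CCc2ccccc2)c2c(OCc3ccccc3)cc(OCc3ccccc3)c3C(=O)C4OC4(c4ccccc4)Oc23)ccc1OCc1ccccc1
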